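The oxane ring (O1, C2 carrying the acrylic acid, C3, C4, C5 carrying the side chain C7–C8–C9, C6) is opened at C3–C4, the one ring bond whose two carbons are both plain CH2 groups. Ring-closing metathesis of an acyclic diene ether with a vinyl group on C2 and another on C5 makes this bond and the ring in a single operation, so both ring stereocentres are installed beforehand on open chains by two iridium-catalysed allylic substitutions. The precursor is the (S,S)-configured ether in which O1 links the vinyl carbinol carbon C2 to C6, and C5 carries its vinyl group and a CH2CO2Me arm; C9 is set afterwards by reagent-controlled ketone reduction.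

Key step: step 9

Remark: (E)-but-2-ene-1,4-diol is taken as purchasable, and the ligand antipodes in steps 5 and 7 follow the usual facial rule of the iridium–phosphoramidite catalyst as recalled, not checked against a source (the (Sa,Sc,Sc) ligand gives the R malonate from cinnamyl methyl carbonate).

Abbreviations: TBDPS = tert-butyl(diphenyl)silyl; L = the phosphoramidite from 1,1'-bi-2-naphthol and bis(1-phenylethyl)amine; TBD = 1,5,7-triazabicyclo[4.4.0]dec-5-ene; TEMPO = 2,2,6,6-tetramethylpiperidin-1-oxyl; Tf = trifluoromethanesulfonyl. Atom labels in the Why lines are those of the first paragraph.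

Step 1
Reactants: 1 but-3-yn-1-ol
Product: 2 4-(TBDPS-oxy)but-1-yne
Conditions: TBDPSCl, imidazole, DMF, rt
Reagents that add atoms: tert-butyl(chloro)diphenylsilane CC(C)(C)[Si](Cl)(c1ccccc1)c1ccccc1
Why: Silylation of the primary alcohol with an imidazole-activated silyl chloride is routine, and this robust silyl ether should last through base, hydride, dilute acid and oxidants until step 17.

Step 2
Reactants: 2 4-(TBDPS-oxy)but-1-yne
Product: 4 5-(TBDPS-oxy)pent-2-yn-1-ol, via lithium acetylide 3 (not isolated)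
Conditions: n-BuLi, THF, −78 °C; (CH2O)n, −78 °C → rt; H2O
Reagents that add atoms: formaldehyde (as paraformaldehyde) C=O
Why: Deprotonation of the terminal alkyne and addition of the acetylide to formaldehyde (alkynylation of an aldehyde) should give the propargylic alcohol one carbon longer.

Step 3
Reactants: 4 5-(TBDPS-oxy)pent-2-yn-1-ol
Product: 5 (2E)-5-(TBDPS-oxy)pent-2-en-1-ol
Conditions: NaAlH2(OCH2CH2OMe)2, THF, 0 °C → rt; aq. potassium sodium tartrate
Reagents that add atoms: none
Why: Hydroxyl-directed trans-hydroalumination of the propargylic alcohol and protonolysis should give only the E allylic alcohol, the geometry that iridium allyl chemistry requires.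

Step 4
Reactants: 5 (2E)-5-(TBDPS-oxy)pent-2-en-1-ol
Product: 6 tert-butyl (2E)-5-(TBDPS-oxy)pent-2-en-1-yl carbonate
Conditions: Boc2O, n-Bu4NHSO4 (cat.), 30% aq. NaOH, CH2Cl2, 0 °C → rt
Reagents that add atoms: di-tert-butyl dicarbonate CC(C)(C)OC(=O)OC(=O)OC(C)(C)C
Why: Phase-transfer O-acylation gives the tert-butyl carbonate, whose leaving group ends as carbon dioxide and the non-nucleophilic tert-butoxide, so no competing alkoxide can attack the allyl complex in step 5.

Step 5
Reactants: 6 tert-butyl (2E)-5-(TBDPS-oxy)pent-2-en-1-yl carbonate; 7 (2E)-but-2-ene-1,4-diol (5 equiv)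
Product: 8 (2E)-4-{[(3S)-5-(TBDPS-oxy)pent-1-en-3-yl]oxy}but-2-en-1-ol
Conditions: [Ir(cod)Cl]2 (2 mol %), (Ra,Rc,Rc)-L (4 mol %), n-PrNH2 pre-activation, K3PO4, THF, rt
Reagents that add atoms: none
Why: Iridium-catalysed asymmetric allylic etherification, in which the cyclometalated iridium–phosphoramidite complex ionises the linear carbonate and the primary alkoxide attacks the substituted allyl terminus to give the branched ether; the (Ra,Rc,Rc) ligand fixes the face and so sets C2 as S, while the excess of the symmetrical diol limits double allylation.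

Step 6
Reactants: 8 (2E)-4-{[(3S)-5-(TBDPS-oxy)pent-1-en-3-yl]oxy}but-2-en-1-ol
Product: 9 methyl (2E)-4-{[(3S)-5-(TBDPS-oxy)pent-1-en-3-yl]oxy}but-2-en-1-yl carbonate
Conditions: ClCO2Me, pyridine, CH2Cl2, 0 °C
Reagents that add atoms: methyl chloroformate COC(=O)Cl
Why: O-Acylation of the primary allylic alcohol gives the methyl carbonate, the standard leaving group for iridium-catalysed alkylation, whose methoxide by-product later serves as the base for the malonate.

Step 7
Reactants: 9 methyl (2E)-4-{[(3S)-5-(TBDPS-oxy)pent-1-en-3-yl]oxy}but-2-en-1-yl carbonate; 10 dimethyl malonate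
Product: 11 dimethyl 2-[(2R)-1-{[(3S)-5-(TBDPS-oxy)pent-1-en-3-yl]oxy}but-3-en-2-yl]propanedioate
Conditions: [Ir(cod)Cl]2 (2 mol %), (Sa,Sc,Sc)-L (4 mol %), TBD (8 mol %), THF, rt
Reagents that add atoms: none
Why: Iridium-catalysed asymmetric allylic alkylation under salt-free conditions, in which the malonate adds to the alkoxymethyl-bearing terminus of the allyl complex (branched selectivity typical of 4-alkoxybut-2-enyl carbonates) and the (Sa,Sc,Sc) ligand, overriding the remote C2 centre, sets C5; the E carbonate is used because Z carbonates react through anti-allyl complexes with eroded selectivity.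

Step 8
Reactants: 11 dimethyl 2-[(2R)-1-{[(3S)-5-(TBDPS-oxy)pent-1-en-3-yl]oxy}but-3-en-2-yl]propanedioate
Product: 12 methyl (3S)-3-({[(3S)-5-(TBDPS-oxy)pent-1-en-3-yl]oxy}methyl)pent-4-enoate
Conditions: NaCl, H2O, DMSO, 150 °C
Reagents that add atoms: none
Why: Krapcho dealkoxycarbonylation, in which chloride demethylates one ester and the carboxylate loses carbon dioxide, leaves the CH2CO2Me arm on C5; no stereocentre lies α to a carbonyl, so nothing can epimerise (the descriptor at C5 changes from R to S only because the priorities change).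

Step 9
Reactants: 12 methyl (3S)-3-({[(3S)-5-(TBDPS-oxy)pent-1-en-3-yl]oxy}methyl)pent-4-enoate
Product: 13 methyl 2-{(3S,6S)-6-[2-(TBDPS-oxy)ethyl]-3,6-dihydro-2H-pyran-3-yl}acetate (2,5-trans in the route numbering)
Conditions: second-generation Grubbs catalyst RuCl2(=CHPh)(PCy3)(H2IMes) (3 mol %), CH2Cl2 (0.01 M), 40 °C
Reagents that add atoms: none
Why: The ruthenium benzylidene first exchanges onto one of the two monosubstituted vinyl groups, the new alkylidene adds to the other vinyl group to give a ruthenacyclobutane, and cycloreversion releases the ring alkene while ethene escapes and makes the closure irreversible. The closest known reaction type is the ring-closing metathesis of allyl homoallyl ethers to 3,6-dihydro-2H-pyrans. The six-membered ring O1–C2–C3–C4–C5–C6 is closed by joining the internal carbons of the C2 and C5 vinyl groups as the C3=C4 double bond, a six-membered metathesis closure favoured by the short C2–O1–C6–C5 tether. No stereocentre is formed, so the S configurations installed at C2 and C5 in steps 5 and 7 pass unchanged into the 2,5-trans ring. The step needs cyclisation to win over oligomerisation and the double bond to stay at C3=C4 instead of moving toward the allylic hydrogens on C2 or C5. High dilution, two unhindered terminal alkenes as the only alkenes present, a mild temperature and the inertness of ester and silyl ether toward the catalyst should secure this.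

Step 10
Reactants: 13 methyl 2-{(3S,6S)-6-[2-(TBDPS-oxy)ethyl]-3,6-dihydro-2H-pyran-3-yl}acetate
Product: 14 methyl 2-{(3R,6R)-6-[2-(TBDPS-oxy)ethyl]oxan-3-yl}acetate
Conditions: H2 (1 atm), PtO2, EtOAc, rt
Reagents that add atoms: none
Why: Heterogeneous hydrogenation of the only alkene, with platinum chosen over palladium to avoid double-bond migration into the enol ether position and hydrogenolysis of the allylic C2–O1 bond, so C2 and C5 stay as set (descriptors change by priority only).

Step 11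
Reactants: 14 methyl 2-{(3R,6R)-6-[2-(TBDPS-oxy)ethyl]oxan-3-yl}acetate
Product: 15 2-{(3R,6R)-6-[2-(TBDPS-oxy)ethyl]oxan-3-yl}acetaldehyde
Conditions: i-Bu2AlH (1.1 equiv), CH2Cl2, −78 °C; MeOH, aq. potassium sodium tartrate
Reagents that add atoms: none
Why: Partial reduction of the methyl ester at −78 °C should stop at the tetrahedral aluminium hemiacetal, which releases the C8 aldehyde only on work-up.

Step 12
Reactants: 15 2-{(3R,6R)-6-[2-(TBDPS-oxy)ethyl]oxan-3-yl}acetaldehyde
Product: 17 3-{(3R,6R)-6-[2-(TBDPS-oxy)ethyl]oxan-3-yl}propanal, via methyl enol ether 16 (not isolated)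
Conditions: Ph3P(CH2OMe)Cl, KN(SiMe3)2, THF, 0 °C; then 2 M aq. HCl, rt
Reagents that add atoms: (methoxymethyl)triphenylphosphonium chloride COC[P+](c1ccccc1)(c1ccccc1)c1ccccc1.[Cl-]; water O
Why: Wittig methoxymethylenation gives the enol ether, whose acid hydrolysis in the same flask should deliver the aldehyde homologated by one carbon (C9), the silyl ether tolerating brief dilute acid.

Step 13
Reactants: 18 geranylacetone
Product: 20 (5E)-6,10-dimethylundeca-1,5,9-trien-2-yl trifluoromethanesulfonate, via potassium enolate 19 (not isolated)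
Conditions: KN(SiMe3)2, THF, −78 °C; PhNTf2, −78 °C → 0 °C
Reagents that add atoms: N-phenylbis(trifluoromethanesulfonimide) O=S(=O)(N(c1ccccc1)S(=O)(=O)C(F)(F)F)C(F)(F)F
Why: Kinetic deprotonation of the methyl ketone at its methyl group by the bulky amide base and O-sulfonylation of the terminal enolate should give the 1,1-disubstituted alkenyl triflate without touching the trisubstituted alkenes.

Step 14
Reactants: 17 3-{(3R,6R)-6-[2-(TBDPS-oxy)ethyl]oxan-3-yl}propanal; 20 (5E)-6,10-dimethylundeca-1,5,9-trien-2-yl trifluoromethanesulfonate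
Product: 22 (7E)-8,12-dimethyl-4-methylidene-1-{(3S,6R)-6-[2-(TBDPS-oxy)ethyl]oxan-3-yl}trideca-7,11-dien-3-ol (both epimers at the carbinol carbon C9), via alkenylchromium dichloride 21 (not isolated)
Conditions: CrCl2 (4 equiv), NiCl2 (2 mol %), DMF, rt
Reagents that add atoms: none
Why: Nozaki–Hiyama–Kishi coupling, in which zerovalent nickel inserts into the C–O bond of the triflate, transmetalation gives the alkenyl species of trivalent chromium and this adds chemoselectively to the aldehyde; the remote ring centres exert no control, so both C9 epimers are expected and are carried on together.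

Step 15
Reactants: 22 (7E)-8,12-dimethyl-4-methylidene-1-{(3S,6R)-6-[2-(TBDPS-oxy)ethyl]oxan-3-yl}trideca-7,11-dien-3-ol (C9 epimers)
Product: 23 (7E)-8,12-dimethyl-4-methylidene-1-{(3R,6R)-6-[2-(TBDPS-oxy)ethyl]oxan-3-yl}trideca-7,11-dien-3-one
Conditions: Dess–Martin periodinane, CH2Cl2, rt
Reagents that add atoms: none
Why: Dess–Martin oxidation of the secondary allylic alcohol converges both epimers on one α-methylene ketone and erases the uncontrolled centre.

Step 16
Reactants: 23 (7E)-8,12-dimethyl-4-methylidene-1-{(3R,6R)-6-[2-(TBDPS-oxy)ethyl]oxan-3-yl}trideca-7,11-dien-3-one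
Product: 24 (3R,7E)-8,12-dimethyl-4-methylidene-1-{(3S,6R)-6-[2-(TBDPS-oxy)ethyl]oxan-3-yl}trideca-7,11-dien-3-ol
Conditions: (S)-2-methyl-CBS-oxazaborolidine (20 mol %), catecholborane (1.5 equiv), toluene, −78 °C
Reagents that add atoms: none
Why: Corey–Bakshi–Shibata reduction, in which the ketone binds the ring boron of the (S)-oxazaborolidine with the α-branched alkenyl group as the large substituent and hydride is delivered from the nitrogen-bound catecholborane to one face, should set C9 as R by analogy with (R)-1-phenylethanol from acetophenone; catecholborane at −78 °C does not hydroborate the alkenes.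

Step 17
Reactants: 24 (3R,7E)-8,12-dimethyl-4-methylidene-1-{(3S,6R)-6-[2-(TBDPS-oxy)ethyl]oxan-3-yl}trideca-7,11-dien-3-ol
Product: 25 (3R,7E)-1-[(3S,6R)-6-(2-hydroxyethyl)oxan-3-yl]-8,12-dimethyl-4-methylidenetrideca-7,11-dien-3-ol
Conditions: n-Bu4NF, THF, 0 °C → rt
Reagents that add atoms: none
Why: Fluoride cleaves the Si–O bond (silyl ether deprotection) and leaves the allylic alcohol and the alkenes untouched.

Step 18
Reactants: 25 (3R,7E)-1-[(3S,6R)-6-(2-hydroxyethyl)oxan-3-yl]-8,12-dimethyl-4-methylidenetrideca-7,11-dien-3-ol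
Product: 26 2-{(2R,5S)-5-[(3R,7E)-3-hydroxy-8,12-dimethyl-4-methylidenetrideca-7,11-dien-1-yl]oxan-2-yl}acetaldehyde
Conditions: TEMPO (10 mol %), PhI(OAc)2 (1.1 equiv), CH2Cl2, rt
Reagents that add atoms: none
Why: Oxoammonium (TEMPO) oxidation is selective for the unhindered primary alcohol over the hindered secondary allylic alcohol and stops at the aldehyde.

Step 19
Reactants: 26 2-{(2R,5S)-5-[(3R,7E)-3-hydroxy-8,12-dimethyl-4-methylidenetrideca-7,11-dien-1-yl]oxan-2-yl}acetaldehyde
Product: 28 2-{(2R,5S)-5-[(3R,7E)-3-hydroxy-8,12-dimethyl-4-methylidenetrideca-7,11-dien-1-yl]oxan-2-yl}prop-2-enal, via Mannich base 27 (not isolated)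
Conditions: Me2N=CH2 I (Eschenmoser's salt), Et3N, CH2Cl2, rt
Reagents that add atoms: N,N-dimethylmethylideneammonium iodide C=[N+](C)C.[I-]
Why: Mannich reaction of the aldehyde enol with the iminium salt and base-induced loss of dimethylamine (α-methylenation) should give the 2-substituted acrolein, the mild amine base at room temperature being chosen to keep β-elimination of the ring oxygen at C2 from competing.

Step 20
Reactants: 28 2-{(2R,5S)-5-[(3R,7E)-3-hydroxy-8,12-dimethyl-4-methylidenetrideca-7,11-dien-1-yl]oxan-2-yl}prop-2-enal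
Product: 29 2-{(2R,5S)-5-[(3R,7E)-3-hydroxy-8,12-dimethyl-4-methylidenetrideca-7,11-dien-1-yl]oxan-2-yl}prop-2-enoic acid
Conditions: NaClO2, NaH2PO4, 2-methylbut-2-ene, t-BuOH/H2O, 0 °C → rt
Reagents that add atoms: sodium chlorite [Na+].[O-]Cl=O
Why: Pinnick oxidation by chlorous acid converts the enal into the acrylic acid without touching the alkenes or the secondary alcohol, the scavenger alkene consuming the hypochlorous acid formed.

Compound list
1 | but-3-yn-1-ol | C#CCCO | starting material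
2 | 4-(TBDPS-oxy)but-1-yne | C#CCCO[Si](c1ccccc1)(c1ccccc1)C(C)(C)C | intermediate
3 | [4-(TBDPS-oxy)but-1-yn-1-yl]lithium | [Li]C#CCCO[Si](c1ccccc1)(c1ccccc1)C(C)(C)C | intermediate
4 | 5-(TBDPS-oxy)pent-2-yn-1-ol | OCC#CCCO[Si](c1ccccc1)(c1ccccc1)C(C)(C)C | intermediate
5 | (2E)-5-(TBDPS-oxy)pent-2-en-1-ol | OC/C=C/CCO[Si](c1ccccc1)(c1ccccc1)C(C)(C)C | intermediate
6 | tert-butyl (2E)-5-(TBDPS-oxy)pent-2-en-1-yl carbonate | CC(C)(C)OC(=O)OC/C=C/CCO[Si](c1ccccc1)(c1ccccc1)C(C)(C)C | intermediate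
7 | (2E)-but-2-ene-1,4-diol | OC/C=C/CO | starting material
8 | (2E)-4-{[(3S)-5-(TBDPS-oxy)pent-1-en-3-yl]oxy}but-2-en-1-ol | OC/C=C/CO[C@H](C=C)CCO[Si](c1ccccc1)(c1ccccc1)C(C)(C)C | intermediate
9 | methyl (2E)-4-{[(3S)-5-(TBDPS-oxy)pent-1-en-3-yl]oxy}but-2-en-1-yl carbonate | COC(=O)OC/C=C/CO[C@H](C=C)CCO[Si](c1ccccc1)(c1ccccc1)C(C)(C)C | intermediate
10 | dimethyl malonate | COC(=O)CC(=O)OC | starting material
11 | dimethyl 2-[(2R)-1-{[(3S)-5-(TBDPS-oxy)pent-1-en-3-yl]oxy}but-3-en-2-yl]propanedioate | COC(=O)C(C(=O)OC)[C@H](CO[C@H](C=C)CCO[Si](c1ccccc1)(c1ccccc1)C(C)(C)C)C=C | intermediate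
12 | methyl (3S)-3-({[(3S)-5-(TBDPS-oxy)pent-1-en-3-yl]oxy}methyl)pent-4-enoate (diene ether, precursor of the key step) | COC(=O)C[C@H](CO[C@H](C=C)CCO[Si](c1ccccc1)(c1ccccc1)C(C)(C)C)C=C | intermediate
13 | methyl 2-{(3S,6S)-6-[2-(TBDPS-oxy)ethyl]-3,6-dihydro-2H-pyran-3-yl}acetate (trans; product of the key step) | COC(=O)C[C@H]1C=C[C@H](CCO[Si](c2ccccc2)(c2ccccc2)C(C)(C)C)OC1 | intermediate
14 | methyl 2-{(3R,6R)-6-[2-(TBDPS-oxy)ethyl]oxan-3-yl}acetate | COC(=O)C[C@H]1CC[C@H](CCO[Si](c2ccccc2)(c2ccccc2)C(C)(C)C)OC1 | intermediate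
15 | 2-{(3R,6R)-6-[2-(TBDPS-oxy)ethyl]oxan-3-yl}acetaldehyde | O=CC[C@H]1CC[C@H](CCO[Si](c2ccccc2)(c2ccccc2)C(C)(C)C)OC1 | intermediate
16 | (2R,5R)-2-[2-(TBDPS-oxy)ethyl]-5-(3-methoxyprop-2-en-1-yl)oxane, E/Z mixture at the enol ether | COC=CC[C@H]1CC[C@H](CCO[Si](c2ccccc2)(c2ccccc2)C(C)(C)C)OC1 | intermediate
17 | 3-{(3R,6R)-6-[2-(TBDPS-oxy)ethyl]oxan-3-yl}propanal | O=CCC[C@H]1CC[C@H](CCO[Si](c2ccccc2)(c2ccccc2)C(C)(C)C)OC1 | intermediate
18 | geranylacetone, (5E)-6,10-dimethylundeca-5,9-dien-2-one | CC(=O)CC/C=C(\C)CCC=C(C)C | starting material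
19 | potassium (5E)-6,10-dimethylundeca-1,5,9-trien-2-olate | C=C([O-])CC/C=C(\C)CCC=C(C)C.[K+] | intermediate
20 | (5E)-6,10-dimethylundeca-1,5,9-trien-2-yl trifluoromethanesulfonate | C=C(OS(=O)(=O)C(F)(F)F)CC/C=C(\C)CCC=C(C)C | intermediate
21 | [(5E)-6,10-dimethylundeca-1,5,9-trien-2-yl]chromium dichloride | C=C([Cr](Cl)Cl)CC/C=C(\C)CCC=C(C)C | intermediate
22 | (7E)-8,12-dimethyl-4-methylidene-1-{(3S,6R)-6-[2-(TBDPS-oxy)ethyl]oxan-3-yl}trideca-7,11-dien-3-ol, both epimers at C3 of the chain (C9) | C=C(CC/C=C(\C)CCC=C(C)C)C(O)CC[C@H]1CC[C@H](CCO[Si](c2ccccc2)(c2ccccc2)C(C)(C)C)OC1 | intermediate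
23 | (7E)-8,12-dimethyl-4-methylidene-1-{(3R,6R)-6-[2-(TBDPS-oxy)ethyl]oxan-3-yl}trideca-7,11-dien-3-one | C=C(CC/C=C(\C)CCC=C(C)C)C(=O)CC[C@H]1CC[C@H](CCO[Si](c2ccccc2)(c2ccccc2)C(C)(C)C)OC1 | intermediate
24 | (3R,7E)-8,12-dimethyl-4-methylidene-1-{(3S,6R)-6-[2-(TBDPS-oxy)ethyl]oxan-3-yl}trideca-7,11-dien-3-ol | C=C(CC/C=C(\C)CCC=C(C)C)[C@H](O)CC[C@H]1CC[C@H](CCO[Si](c2ccccc2)(c2ccccc2)C(C)(C)C)OC1 | intermediate
25 | (3R,7E)-1-[(3S,6R)-6-(2-hydroxyethyl)oxan-3-yl]-8,12-dimethyl-4-methylidenetrideca-7,11-dien-3-ol | C=C(CC/C=C(\C)CCC=C(C)C)[C@H](O)CC[C@H]1CC[C@H](CCO)OC1 | intermediate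
26 | 2-{(2R,5S)-5-[(3R,7E)-3-hydroxy-8,12-dimethyl-4-methylidenetrideca-7,11-dien-1-yl]oxan-2-yl}acetaldehyde | C=C(CC/C=C(\C)CCC=C(C)C)[C@H](O)CC[C@H]1CC[C@H](CC=O)OC1 | intermediate
27 | 3-(dimethylamino)-2-{(2R,5S)-5-[(3R,7E)-3-hydroxy-8,12-dimethyl-4-methylidenetrideca-7,11-dien-1-yl]oxan-2-yl}propanal, both epimers at C2 of the propanal | C=C(CC/C=C(\C)CCC=C(C)C)[C@H](O)CC[C@H]1CC[C@H](C(CN(C)C)C=O)OC1 | intermediate
28 | 2-{(2R,5S)-5-[(3R,7E)-3-hydroxy-8,12-dimethyl-4-methylidenetrideca-7,11-dien-1-yl]oxan-2-yl}prop-2-enal | C=C(CC/C=C(\C)CCC=C(C)C)[C@H](O)CC[C@H]1CC[C@H](C(=C)C=O)OC1 | intermediate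
29 | 2-{(2R,5S)-5-[(3R,7E)-3-hydroxy-8,12-dimethyl-4-methylidenetrideca-7,11-dien-1-yl]oxan-2-yl}prop-2-enoic acid | C=C(CC/C=C(\C)CCC=C(C)C)[C@H](O)CC[C@H]1CC[C@H](C(=C)C(=O)O)OC1 | target

Total step count: 20.
Longest linear sequence: 19 steps (steps 1–12 and 14–20, from but-3-yn-1-ol); step 13 is a one-step side branch.

Steps most likely to fail

Step 5. The free diol may be allylated twice, may slow the catalyst by binding as an alkoxide, or may attack the unsubstituted allyl terminus, and a weak or reversed facial preference would erode or invert C2. The fallback sets out from 5 and returns at 8; it makes C2 by reagent-controlled epoxidation instead of allylic substitution. Sharpless asymmetric epoxidation of 5 (Ti(OiPr)4, L-(+)-diethyl tartrate, t-BuOOH, 4 Å sieves, CH2Cl2, −20 °C) should give the epoxy alcohol [(2S,3S)-3-[2-(TBDPS-oxy)ethyl]oxiran-2-yl]methanol F1. Iodination (I2, PPh3, imidazole, THF) gives the iodide (2R,3S)-2-(iodomethyl)-3-[2-(TBDPS-oxy)ethyl]oxirane F2. Zinc dust in ethanol at reflux opens F2 reductively to the allylic alcohol (3S)-5-(TBDPS-oxy)pent-1-en-3-ol F3, whose carbinol centre is the epoxide carbon left untouched. Williamson alkylation (NaH, excess (E)-1,4-dibromobut-2-ene, THF, 0 °C) gives the bromide (3S)-3-{[(2E)-4-bromobut-2-en-1-yl]oxy}-5-(TBDPS-oxy)pent-1-ene F4. Displacement with KOAc in DMF gives the acetate (2E)-4-{[(3S)-5-(TBDPS-oxy)pent-1-en-3-yl]oxy}but-2-en-1-yl acetate F5, and K2CO3 in MeOH returns 8.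

Step 7. Attack at the terminal allyl carbon (linear malonate) or insufficient facial control with the ether-bearing carbonate would spoil C5. The fallback sets out from 8 and returns at 12; it makes C5 by auxiliary-controlled conjugate addition. Oxidation of 8 (TEMPO, PhI(OAc)2, MeCN/H2O) gives the acid (2E)-4-{[(3S)-5-(TBDPS-oxy)pent-1-en-3-yl]oxy}but-2-enoic acid F6. Its mixed pivalic anhydride (t-BuCOCl, Et3N, THF) is acylated onto the lithium salt of (4R)-4-phenyl-1,3-oxazolidin-2-one to give the imide (4R)-3-[(2E)-4-{[(3S)-5-(TBDPS-oxy)pent-1-en-3-yl]oxy}but-2-enoyl]-4-phenyl-1,3-oxazolidin-2-one F7. CH2=CHMgBr with CuBr·SMe2 in THF at −40 °C should add the vinyl group to the β-carbon anti to the phenyl group of the magnesium-chelated s-cis imide, giving (4R)-3-[(3S)-3-({[(3S)-5-(TBDPS-oxy)pent-1-en-3-yl]oxy}methyl)pent-4-enoyl]-4-phenyl-1,3-oxazolidin-2-one F8. NaOMe in MeOH at 0 °C then releases 12 and the auxiliary.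

Step 16. Weak discrimination between the alkenyl and alkyl substituents of the ketone, or competing conjugate reduction of the s-cis enone, would give an epimer mixture at C9 or a saturated ketone. The fallback sets out from 17 and 20 and returns at 24; it creates C9 in the carbon–carbon bond-forming event itself. A catalytic asymmetric Nozaki–Hiyama–Kishi coupling (CrCl2 with a chiral sulfonamide–oxazoline ligand and Et3N, NiCl2, Mn, Cp2ZrCl2, MeCN, rt) is run with the ligand antipode that delivers the 9R alcohol, so 22 and 23 are not needed.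

Further compounds
F1 | step 5 | [(2S,3S)-3-[2-(TBDPS-oxy)ethyl]oxiran-2-yl]methanol | OC[C@@H]1O[C@H]1CCO[Si](c2ccccc2)(c2ccccc2)C(C)(C)C
F2 | step 5 | (2R,3S)-2-(iodomethyl)-3-[2-(TBDPS-oxy)ethyl]oxirane | IC[C@@H]1O[C@H]1CCO[Si](c2ccccc2)(c2ccccc2)C(C)(C)C
F3 | step 5 | (3S)-5-(TBDPS-oxy)pent-1-en-3-ol | C=C[C@@H](O)CCO[Si](c1ccccc1)(c1ccccc1)C(C)(C)C
F4 | step 5 | (3S)-3-{[(2E)-4-bromobut-2-en-1-yl]oxy}-5-(TBDPS-oxy)pent-1-ene | BrC/C=C/CO[C@H](C=C)CCO[Si](c1ccccc1)(c1ccccc1)C(C)(C)C
F5 | step 5 | (2E)-4-{[(3S)-5-(TBDPS-oxy)pent-1-en-3-yl]oxy}but-2-en-1-yl acetate | CC(=O)OC/C=C/CO[C@H](C=C)CCO[Si](c1ccccc1)(c1ccccc1)C(C)(C)C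
F6 | step 7 | (2E)-4-{[(3S)-5-(TBDPS-oxy)pent-1-en-3-yl]oxy}but-2-enoic acid | OC(=O)/C=C/CO[C@H](C=C)CCO[Si](c1ccccc1)(c1ccccc1)C(C)(C)C
F7 | step 7 | (4R)-3-[(2E)-4-{[(3S)-5-(TBDPS-oxy)pent-1-en-3-yl]oxy}but-2-enoyl]-4-phenyl-1,3-oxazolidin-2-one | O=C(/C=C/CO[C@H](C=C)CCO[Si](c1ccccc1)(c1ccccc1)C(C)(C)C)N1C(=O)OC[C@H]1c1ccccc1
F8 | step 7 | (4R)-3-[(3S)-3-({[(3S)-5-(TBDPS-oxy)pent-1-en-3-yl]oxy}methyl)pent-4-enoyl]-4-phenyl-1,3-oxazolidin-2-one | O=C(C[C@H](CO[C@H](C=C)CCO[Si](c1ccccc1)(c1ccccc1)C(C)(C)C)C=C)N1C(=O)OC[C@H]1c1ccccc1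
F0 | step 16 | none | none
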